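All runs were computed with constants of no real substance; noise was put on by code.

With time the rate in the oak run climbs: from its first to its second reading time rises 2.50-fold and X 5.80-fold, close to the square of time, which marks an induction period.

| flask | Z | G | E | remark |
|---|---|---|---|---|
| oak | 0.10 M | 0.40 M | 0.14 mM | run made earlier |
| larch | 0.10 M | 0.40 M | 0.22 mM | run made earlier |
| elm | 0.15 M | 0.40 M | 0.10 mM | run made earlier |
| flask | 0.10 M | 0.400 M | 0.10 mM |  |

- oak (time / d: X / %, Z / %): 0.250: 4.5, 95.3; 0.625: 26.1, 73.5; 1.25: 84.6, 16.0; 3.00: 99.4, 0
- larch (time / d: X / %, Z / %): 0.417: 19.8, 79.9; 1.04: 93.6, 7.1; 2.08: 100.1, 0; 3.00: 100.1, 0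
- elm (time / d: X / %, Z / %): 0.250: 2.3, 97.8; 0.625: 12.1, 88.2; 1.25: 37.1, 62.6; 3.00: 99.8, 0.1

(standard deviation of a reading: 0.3 percentage points)

* factor on the rate of making X when 10% of the Z are converted if G is charged twice over
* factor on the rate when 10% of the Z are converted if E is charged at 0.010 mM instead

- no earlier run changes the charge of G; that part of a forecast is a guess

The charge of Z, by hand, would raise a first-order rate. At 0.625 d, however, oak holds 186 X per E charged and elm, with 1.50 times the Z, holds 182, so the runs read as zero order in Z.

The charge of E, by hand, scales X at a given time, and the first readings show it: X per E charged over the square of time, the climb, reads 1.01 in larch as a multiple of oak. This flask needs 100 X per E charged, and the first larch reading holds 90.0 at 0.417 d, so this flask reaches 10% at 0.440 d, its tenth time, the reading time scaled by the root of the X per E needed over the X per E held.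

With 0.010 mM E the tenth time is 1.39 d. While the square law holds, the rate at that point goes as [E] times the tenth time, a factor of 0.316. But the climb in oak has sunk to 0.752 of its first reading by 1.25 d, and at a steady rate the factor is 0.100. The reckoning here takes the midpoint, 0.208.

G, never varied, would by hand give a factor between 1 and 2, which is a guess.

The forecast says 1.5 and 0.21, holding that “The rate is first order in E”.

The simulation gives 1.49 and 0.222.

    Z + D → L (k = 9.20 × 10⁻⁵ M⁻¹ s⁻¹)
    Z + G + D → X + D, rate k2*[Z]*[G]*[D]/(1 + ([Z]/sat2)) (3.40 mM, k = 59.0 M⁻² s⁻¹)
    E → D (k = 2.10 × 10⁻⁶ s⁻¹)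

This flask passes 10% at 0.437 d, against the tenth time of 0.440 d, with 6.48% of its catalyst as D and 1.14% as L. The flask with 0.010 mM E, which holds 74.2% of its catalyst as E at that conversion, passes 10% at 1.65 d by the clock of E into D, later than its tenth time of 1.39 d, with 11.4% of its catalyst as L.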